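Ring A is cut at C7–C7a and C4–C5 into two non-aromatic three-carbon partners. The feature used is that C7a–O1 and C3a–C3 of the benzofuran form the enol-ether double bond of a 4,5-dihydrofuran, so C7a and C4 can be delivered as the β-carbon and the ester carbon of a cyclic β-alkoxy-β-(methylthio)acrylate (fragment 1), which already carries the C2 stereocentre. In one flask the central carbon of the cinnamoyl diketone (fragment 2) replaces the methylthio group at C7a and C5 then closes onto the ester, so the hexasubstituted phloroglucinol ring A appears with all substituents placed. Enone hydrogenation and desilylation complete the synthesis.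

Key step: step 8

Remark on locants: benzofuran numbering (O1, C2, C3, C3a, C4–C7, C7a) is used for ring A and the dihydrofuran throughout.
Remark on fragment 2: the diketone has to be the ten-carbon chain 9-methyldeca-1,8-diene-3,5-dione, because the methylene that becomes C5 must already carry the complete 3-methylbut-2-enyl group; a nona-1,7-diene chain would leave C5 one carbon short.
Remark on tautomers: the malonate-derived lactone is carried as a mixture of epimers at its ester-bearing carbon and the thionated lactone is drawn as the thione, although it should exist largely as the chelated enethiol; that carbon becomes sp2 in fragment 1.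

Step 1
Reactants: 1 methyl (2S)-oxirane-2-carboxylate
Product: 2 2-[(2S)-oxiran-2-yl]propan-2-ol
Conditions: MeMgCl (2.3 equiv), THF, −78 → −30 °C; aq. NH4Cl
Reagents that add atoms: methylmagnesium chloride, C[Mg]Cl
Why: Double Grignard addition to the ester should outrun attack on the epoxide at low temperature, and the stereocentre is not involved, so the (S) configuration of 1 is carried over unchanged.

Step 2
Reactants: 2 2-[(2S)-oxiran-2-yl]propan-2-ol
Product: 3 triethyl({2-[(2S)-oxiran-2-yl]propan-2-yl}oxy)silane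
Conditions: Et3SiCl, imidazole, 4-(dimethylamino)pyridine (cat.), DMF, 25 °C
Reagents that add atoms: chlorotriethylsilane, CC[Si](Cl)(CC)CC
Why: Silylation of the tertiary alcohol under nucleophilic catalysis needs neither strong base nor Lewis acid, so Payne rearrangement and epoxide opening should not intervene, and the ether blocks Payne rearrangement in the next step.

Step 3
Reactants: 3 triethyl({2-[(2S)-oxiran-2-yl]propan-2-yl}oxy)silane; 4 dimethyl malonate
Product: 5 methyl (5S)-2-oxo-5-[2-(triethylsilyloxy)propan-2-yl]oxolane-3-carboxylate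
Conditions: NaOMe (1.1 equiv), MeOH, 60 °C; AcOH
Reagents that add atoms: none
Why: Malonate alkylation by SN2 opening of the terminal epoxide at its CH2 is followed by lactonisation of the secondary alkoxide (5-exo-trig), which should be faster than silyl migration between the two oxygens; the C–O bond at the stereocentre is kept, so it stays (S).

Step 4
Reactants: 5 methyl (5S)-2-oxo-5-[2-(triethylsilyloxy)propan-2-yl]oxolane-3-carboxylate
Product: 6 methyl (5S)-2-sulfanylidene-5-[2-(triethylsilyloxy)propan-2-yl]oxolane-3-carboxylate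
Conditions: Lawesson's reagent (0.6 equiv), toluene, 80 °C
Reagents that add atoms: Lawesson's reagent, COc1ccc(cc1)P1(=S)SP(=S)(S1)c1ccc(OC)cc1
Why: Thionation with Lawesson's reagent is faster at a lactone carbonyl than at an acyclic ester, and the first thionation gives a chelated enethiol whose remaining ester is deactivated as a vinylogous thiocarbonate.

Step 5
Reactants: 6 methyl (5S)-2-sulfanylidene-5-[2-(triethylsilyloxy)propan-2-yl]oxolane-3-carboxylate
Product: 7 methyl (5S)-2-(methylsulfanyl)-5-[2-(triethylsilyloxy)propan-2-yl]-4,5-dihydrofuran-3-carboxylate (fragment 1)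
Conditions: MeI, K2CO3, acetone, 0 → 25 °C
Reagents that add atoms: iodomethane, CI
Why: S-Alkylation of the soft enethiolate of a β-thioxo ester should give the β-(methylthio)acrylate, here the cyclic ketene O,S-acetal, and removes the epimeric centre next to the ester.

Step 6
Reactants: 8 acetylacetone; 9 prenyl bromide
Product: 10 8-methylnon-7-ene-2,4-dione
Conditions: LiN(i-Pr)2 (2.1 equiv), THF, −78 → 0 °C; 9, 0 °C; aq. NH4Cl
Reagents that add atoms: none
Why: Alkylation of a 1,3-diketone dianion takes place at the more basic terminal carbanion, which should displace the allylic bromide in SN2 fashion while the central enolate is a spectator.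

Step 7
Reactants: 10 8-methylnon-7-ene-2,4-dione; 11 4-methoxybenzaldehyde
Product: 14 (1E)-1-(4-methoxyphenyl)-9-methyldeca-1,8-diene-3,5-dione (fragment 2), via boron chelate of the starting diketone 12 (not isolated), via boron chelate of the styryl diketone 13 (not isolated)
Conditions: B2O3, B(OBu)3, n-BuNH2 (cat.), EtOAc, 70 °C; then 0.4 M HCl, 60 °C
Reagents that add atoms: none
Why: In this boron-templated aldol condensation of the curcuminoid type, chelation masks the central carbon against Knoevenagel reaction and activates the terminal methyl, which is less hindered than the internal methylene, and dehydration should give the (E)-enone under thermodynamic control.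

Step 8
Reactants: 7 methyl (5S)-2-(methylsulfanyl)-5-[2-(triethylsilyloxy)propan-2-yl]-4,5-dihydrofuran-3-carboxylate (fragment 1); 14 (1E)-1-(4-methoxyphenyl)-9-methyldeca-1,8-diene-3,5-dione (fragment 2)
Product: 16 (2E)-1-[(2S)-4,6-dihydroxy-5-(3-methylbut-2-en-1-yl)-2-[2-(triethylsilyloxy)propan-2-yl]-2,3-dihydro-1-benzofuran-7-yl]-3-(4-methoxyphenyl)prop-2-en-1-one, via dihydrofuranyl diketone adduct 15 (not isolated)
Conditions: KN(SiMe3)2 (1.0 equiv), THF–DMPU, 0 → 60 °C, Ar stream; then LiN(i-Pr)2 (2.2 equiv), −78 → 0 °C; aq. NH4Cl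
Reagents that add atoms: none
Why: Proposed new method: the potassium enolate of 14 should add through its central carbon to C7a of the push–pull alkene 7 (β to the ester, bearing O1 and SMe) and expel methanethiolate, which the much more acidic adduct 15 protonates so that MeSH leaves in the gas stream, making the C7–C7a bond irreversible and leaving no thiolate to add to the enone; LiN(i-Pr)2 then removes a C5 proton and this carbanion closes ring A onto the ester carbon (C4–C5) in a 6-exo-trig Dieckmann step, after which loss of methoxide and enolisation aromatise the ring, the ester oxygen becoming the C4 phenol and the ketone oxygen the C6 phenol. The closest known reaction types are the base-induced [3+3] benzannulation of α-oxo ketene dithioacetals with ketone carbanions and the Claisen cyclisation of polyketo esters to acylphloroglucinols. No stereocentre is formed, and C2 has no acidic neighbour, so it passes through unchanged. The step needs C7 and not C5 to attack C7a, and only C5 to attack the ester: the first is secured by keeping exactly one equivalent of base until 7 is consumed, the second by the cinnamoyl side having no enolisable α-hydrogen. O-Attack of the enolate at C7a or a 6-endo Michael closure of the C5 carbanion onto the enone would be reversible and should drain into the aromatic product, the only irreversible outcome.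

Step 9
Reactants: 16 (2E)-1-[(2S)-4,6-dihydroxy-5-(3-methylbut-2-en-1-yl)-2-[2-(triethylsilyloxy)propan-2-yl]-2,3-dihydro-1-benzofuran-7-yl]-3-(4-methoxyphenyl)prop-2-en-1-one
Product: 17 1-[(2S)-4,6-dihydroxy-5-(3-methylbut-2-en-1-yl)-2-[2-(triethylsilyloxy)propan-2-yl]-2,3-dihydro-1-benzofuran-7-yl]-3-(4-methoxyphenyl)propan-1-one
Conditions: H2 (1 atm), RhCl(PPh3)3 (5 mol %), toluene–EtOH, 25 °C
Reagents that add atoms: none
Why: Homogeneous hydrogenation with RhCl(PPh3)3 discriminates by alkene substitution, so the disubstituted enone C=C should be saturated while the trisubstituted prenyl alkene, the ketone and the free phenols are left alone, and the neutral medium should not promote chalcone-to-flavanone cyclisation.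

Step 10
Reactants: 17 1-[(2S)-4,6-dihydroxy-5-(3-methylbut-2-en-1-yl)-2-[2-(triethylsilyloxy)propan-2-yl]-2,3-dihydro-1-benzofuran-7-yl]-3-(4-methoxyphenyl)propan-1-one
Product: 18 1-[(2S)-4,6-dihydroxy-2-(2-hydroxypropan-2-yl)-5-(3-methylbut-2-en-1-yl)-2,3-dihydro-1-benzofuran-7-yl]-3-(4-methoxyphenyl)propan-1-one
Conditions: Bu4NF, AcOH, THF, 25 °C
Reagents that add atoms: none
Why: Buffered fluoride cleavage of the tertiary triethylsilyl ether avoids acid, under which the ortho-prenyl phenol would cyclise to a chroman, and leaves the C2 stereocentre untouched.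

Compound list
1 | methyl (2S)-oxirane-2-carboxylate | COC(=O)[C@@H]1CO1 | starting material
2 | 2-[(2S)-oxiran-2-yl]propan-2-ol | CC(C)(O)[C@@H]1CO1 | intermediate
3 | triethyl({2-[(2S)-oxiran-2-yl]propan-2-yl}oxy)silane | CC[Si](CC)(CC)OC(C)(C)[C@@H]1CO1 | intermediate
4 | dimethyl malonate | COC(=O)CC(=O)OC | starting material
5 | methyl (5S)-2-oxo-5-[2-(triethylsilyloxy)propan-2-yl]oxolane-3-carboxylate (epimers at C3) | O=C1O[C@H](C(C)(C)O[Si](CC)(CC)CC)CC1C(=O)OC | intermediate
6 | methyl (5S)-2-sulfanylidene-5-[2-(triethylsilyloxy)propan-2-yl]oxolane-3-carboxylate (thione form of the enethiol) | S=C1O[C@H](C(C)(C)O[Si](CC)(CC)CC)CC1C(=O)OC | intermediate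
7 | fragment 1, methyl (5S)-2-(methylsulfanyl)-5-[2-(triethylsilyloxy)propan-2-yl]-4,5-dihydrofuran-3-carboxylate | O1[C@H](C(C)(C)O[Si](CC)(CC)CC)CC(C(=O)OC)=C1SC | intermediate
8 | acetylacetone (pentane-2,4-dione) | CC(=O)CC(C)=O | starting material
9 | prenyl bromide (1-bromo-3-methylbut-2-ene) | CC(C)=CCBr | starting material
10 | 8-methylnon-7-ene-2,4-dione | CC(=O)CC(=O)CCC=C(C)C | intermediate
11 | 4-methoxybenzaldehyde | COc1ccc(C=O)cc1 | starting material
12 | boron chelate of 10, drawn as the dibutoxyboron diketonate (not isolated) | CCCCO[B-]1(OCCCC)OC(C)=CC(CCC=C(C)C)=[O+]1 | intermediate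
13 | boron chelate of 14, drawn as the dibutoxyboron diketonate (not isolated) | CCCCO[B-]1(OCCCC)OC(/C=C/c2ccc(OC)cc2)=CC(CCC=C(C)C)=[O+]1 | intermediate
14 | fragment 2, (1E)-1-(4-methoxyphenyl)-9-methyldeca-1,8-diene-3,5-dione | COc1ccc(/C=C/C(=O)CC(=O)CCC=C(C)C)cc1 | intermediate
15 | methyl (5S)-2-[(1E)-1-(4-methoxyphenyl)-9-methyl-3,5-dioxodeca-1,8-dien-4-yl]-5-[2-(triethylsilyloxy)propan-2-yl]-4,5-dihydrofuran-3-carboxylate (present as its potassium enolate, not isolated) | O1[C@H](C(C)(C)O[Si](CC)(CC)CC)CC(C(=O)OC)=C1C(C(=O)/C=C/c1ccc(OC)cc1)C(=O)CCC=C(C)C | intermediate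
16 | (2E)-1-[(2S)-4,6-dihydroxy-5-(3-methylbut-2-en-1-yl)-2-[2-(triethylsilyloxy)propan-2-yl]-2,3-dihydro-1-benzofuran-7-yl]-3-(4-methoxyphenyl)prop-2-en-1-one | COc1ccc(/C=C/C(=O)c2c(O)c(CC=C(C)C)c(O)c3c2O[C@H](C(C)(C)O[Si](CC)(CC)CC)C3)cc1 | intermediate
17 | 1-[(2S)-4,6-dihydroxy-5-(3-methylbut-2-en-1-yl)-2-[2-(triethylsilyloxy)propan-2-yl]-2,3-dihydro-1-benzofuran-7-yl]-3-(4-methoxyphenyl)propan-1-one | COc1ccc(CCC(=O)c2c(O)c(CC=C(C)C)c(O)c3c2O[C@H](C(C)(C)O[Si](CC)(CC)CC)C3)cc1 | intermediate
18 | 1-[(2S)-4,6-dihydroxy-2-(2-hydroxypropan-2-yl)-5-(3-methylbut-2-en-1-yl)-2,3-dihydro-1-benzofuran-7-yl]-3-(4-methoxyphenyl)propan-1-one | COc1ccc(CCC(=O)c2c(O)c(CC=C(C)C)c(O)c3c2O[C@H](C(C)(C)O)C3)cc1 | target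

Total step count: 10. Longest linear sequence: 8 steps (steps 1–5, then 8–10); steps 6 and 7 form the second branch.

Steps most likely to fail

Step 8. The stabilised diketone enolate may be too weak a nucleophile for the doubly donor-substituted C7a, the later dianion may add to C7a through C5 if 7 is still present, or the Dieckmann closure onto the deactivated vinylogous carbonate may stall. The fallback uses known reaction types only, sets out from 2 and 9 and returns at 18: ring A is taken from an arene and the O1–C7a bond is closed by nucleophilic aromatic substitution. Alcohol 2 is converted with MOMCl and i-Pr2NEt into (2S)-2-[2-(methoxymethoxy)propan-2-yl]oxirane F1, an ether that cannot migrate to a neighbouring alkoxide. 5-Fluorobenzene-1,3-diol is protected as 1-fluoro-3,5-bis(methoxymethoxy)benzene F2, lithiated between the two acetal oxygens (n-BuLi, THF) and alkylated with 9 to give 5-fluoro-1,3-bis(methoxymethoxy)-2-(3-methylbut-2-en-1-yl)benzene F3. Directed lithiation next to fluorine (s-BuLi, −78 °C) and BF3·OEt2-assisted opening of F1 at its CH2 should give (2S)-1-[6-fluoro-2,4-bis(methoxymethoxy)-3-(3-methylbut-2-en-1-yl)phenyl]-3-(methoxymethoxy)-3-methylbutan-2-ol F4. Lithiation of the last ring position (s-BuLi, 2.2 equiv, −78 °C) and acylation with N-methoxy-N-methyl-3-(4-methoxyphenyl)propanamide should give the ortho-fluoro ketone 1-[2-fluoro-3-[(2S)-2-hydroxy-3-(methoxymethoxy)-3-methylbutyl]-4,6-bis(methoxymethoxy)-5-(3-methylbut-2-en-1-yl)phenyl]-3-(4-methoxyphenyl)propan-1-one F5. K2CO3 in DMF then closes the dihydrofuran by intramolecular SNAr of the secondary alkoxide on the ketone-activated C–F carbon, with retention at C2, to give 1-[(2S)-4,6-bis(methoxymethoxy)-2-[2-(methoxymethoxy)propan-2-yl]-5-(3-methylbut-2-en-1-yl)-2,3-dihydro-1-benzofuran-7-yl]-3-(4-methoxyphenyl)propan-1-one F6, and HCl in MeOH at 25 °C removes the three acetals to give 18. Every ring position is fixed by the order of the three metalations, at the price of a longer sequence.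

Step 4. Thionation may fail to discriminate between the lactone and the ester carbonyl or may occur twice, and acidic phosphorus by-products may cleave the silyl ether. The fallback sets out from 5 and returns at 7: the ester is removed before sulfur is introduced and put back afterwards. Krapcho demethoxycarbonylation of 5 (LiCl, wet DMSO, 140 °C) gives (5S)-5-[2-(triethylsilyloxy)propan-2-yl]oxolan-2-one F7, whose single carbonyl is thionated with Lawesson's reagent to (5S)-5-[2-(triethylsilyloxy)propan-2-yl]oxolane-2-thione F8. LiN(i-Pr)2 followed by MeI S-methylates the thioenolate to triethyl({2-[(2S)-5-(methylsulfanyl)-2,3-dihydrofuran-2-yl]propan-2-yl}oxy)silane F9. C-Acylation of this electron-rich ketene O,S-acetal with trichloroacetyl chloride and pyridine gives 2,2,2-trichloro-1-[(5S)-2-(methylsulfanyl)-5-[2-(triethylsilyloxy)propan-2-yl]-4,5-dihydrofuran-3-yl]ethan-1-one F10, and haloform-type cleavage with K2CO3 in MeOH delivers 7.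

Step 9. Hydrogenation may be slow at the chelated, hindered enone, which gives time for cyclisation of the chalcone to the flavanone or for partial saturation of the prenyl alkene. The fallback sets out from 16 and returns at 18: both phenols are capped with Et3SiOTf and 2,6-lutidine to give (2E)-3-(4-methoxyphenyl)-1-[(2S)-5-(3-methylbut-2-en-1-yl)-4,6-bis(triethylsilyloxy)-2-[2-(triethylsilyloxy)propan-2-yl]-2,3-dihydro-1-benzofuran-7-yl]prop-2-en-1-one F11, which cannot cyclise and has no acidic OH. Conjugate hydride transfer with [(Ph3P)CuH]6 in wet toluene, which does not touch isolated alkenes, gives 3-(4-methoxyphenyl)-1-[(2S)-5-(3-methylbut-2-en-1-yl)-4,6-bis(triethylsilyloxy)-2-[2-(triethylsilyloxy)propan-2-yl]-2,3-dihydro-1-benzofuran-7-yl]propan-1-one F12, and Bu4NF removes all three silyl groups to give 18.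

Further compounds
F1 | step 8 | (2S)-2-[2-(methoxymethoxy)propan-2-yl]oxirane | COCOC(C)(C)[C@@H]1CO1
F2 | step 8 | 1-fluoro-3,5-bis(methoxymethoxy)benzene | COCOc1cc(F)cc(OCOC)c1
F3 | step 8 | 5-fluoro-1,3-bis(methoxymethoxy)-2-(3-methylbut-2-en-1-yl)benzene | COCOc1cc(F)cc(OCOC)c1CC=C(C)C
F4 | step 8 | (2S)-1-[6-fluoro-2,4-bis(methoxymethoxy)-3-(3-methylbut-2-en-1-yl)phenyl]-3-(methoxymethoxy)-3-methylbutan-2-ol | COCOc1cc(F)c(C[C@H](O)C(C)(C)OCOC)c(OCOC)c1CC=C(C)C
F5 | step 8 | 1-[2-fluoro-3-[(2S)-2-hydroxy-3-(methoxymethoxy)-3-methylbutyl]-4,6-bis(methoxymethoxy)-5-(3-methylbut-2-en-1-yl)phenyl]-3-(4-methoxyphenyl)propan-1-one | COc1ccc(CCC(=O)c2c(F)c(C[C@H](O)C(C)(C)OCOC)c(OCOC)c(CC=C(C)C)c2OCOC)cc1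
F6 | step 8 | 1-[(2S)-4,6-bis(methoxymethoxy)-2-[2-(methoxymethoxy)propan-2-yl]-5-(3-methylbut-2-en-1-yl)-2,3-dihydro-1-benzofuran-7-yl]-3-(4-methoxyphenyl)propan-1-one | COc1ccc(CCC(=O)c2c(OCOC)c(CC=C(C)C)c(OCOC)c3c2O[C@H](C(C)(C)OCOC)C3)cc1
F7 | step 4 | (5S)-5-[2-(triethylsilyloxy)propan-2-yl]oxolan-2-one | O=C1O[C@H](C(C)(C)O[Si](CC)(CC)CC)CC1
F8 | step 4 | (5S)-5-[2-(triethylsilyloxy)propan-2-yl]oxolane-2-thione | S=C1O[C@H](C(C)(C)O[Si](CC)(CC)CC)CC1
F9 | step 4 | triethyl({2-[(2S)-5-(methylsulfanyl)-2,3-dihydrofuran-2-yl]propan-2-yl}oxy)silane | O1[C@H](C(C)(C)O[Si](CC)(CC)CC)CC=C1SC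
F10 | step 4 | 2,2,2-trichloro-1-[(5S)-2-(methylsulfanyl)-5-[2-(triethylsilyloxy)propan-2-yl]-4,5-dihydrofuran-3-yl]ethan-1-one | O1[C@H](C(C)(C)O[Si](CC)(CC)CC)CC(C(=O)C(Cl)(Cl)Cl)=C1SC
F11 | step 9 | (2E)-3-(4-methoxyphenyl)-1-[(2S)-5-(3-methylbut-2-en-1-yl)-4,6-bis(triethylsilyloxy)-2-[2-(triethylsilyloxy)propan-2-yl]-2,3-dihydro-1-benzofuran-7-yl]prop-2-en-1-one | COc1ccc(/C=C/C(=O)c2c(O[Si](CC)(CC)CC)c(CC=C(C)C)c(O[Si](CC)(CC)CC)c3c2O[C@H](C(C)(C)O[Si](CC)(CC)CC)C3)cc1
F12 | step 9 | 3-(4-methoxyphenyl)-1-[(2S)-5-(3-methylbut-2-en-1-yl)-4,6-bis(triethylsilyloxy)-2-[2-(triethylsilyloxy)propan-2-yl]-2,3-dihydro-1-benzofuran-7-yl]propan-1-one | COc1ccc(CCC(=O)c2c(O[Si](CC)(CC)CC)c(CC=C(C)C)c(O[Si](CC)(CC)CC)c3c2O[C@H](C(C)(C)O[Si](CC)(CC)CC)C3)cc1
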